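The four phenols are masked as methyl ethers and the aldehyde as its diethyl acetal. The benzo ring of the benzofuran is then cut at C4–C5, C6–C7 and C7–C7a, followed by the C3–aryl and C2–aryl bonds.
Enabling feature: on the benzo ring, C4 carries oxygen, C5 hydrogen, C6 the formyl carbon and C7 only hydrogen, and C3a/C7a are shared with the furan ring. This pattern reads as a methoxycarbene carbon on a furan β-carbon, the CH and substituted carbons of a terminal alkyne, one carbonyl ligand, and a free furan α-carbon.
Forward order: the furan ring is bought as 2,3-dibromofuran, and the 4-methoxyphenyl ring is joined at C2, then the 3,5-dimethoxyphenyl ring at C3. Bromine is brought to the last β-carbon by α-bromination and a halogen dance, and the bromide is converted into the chromium carbene complex.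
The benzo ring is closed last by benzannulation with 3,3-diethoxyprop-1-yne. The surplus C7 hydroxyl then leaves through its triflate, the acetal is hydrolysed and the methyl ethers are cleaved.
Stereochemistry: the target has no stereocentre and no configurationally stable axis, so nothing has to be controlled.

Key step: step 6

Assumption: n-BuLi, t-BuLi and LiN(iPr)2 are taken as commercial solutions, and the four carbon building blocks as catalogue chemicals.

Step 1
Reactants: 1 2,3-dibromofuran; 2 4-methoxyphenylboronic acid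
Product: 3 3-bromo-2-(4-methoxyphenyl)furan
Conditions: Pd(PPh3)4 (3 mol %), Na2CO3, DME/H2O, 80 °C (1.0 equiv of 2)
Reagents that add atoms: none
Why: Site-selective Suzuki–Miyaura coupling: zerovalent palladium inserts faster into the C2–Br bond beside the ring oxygen than into the C3–Br bond, a preference established for 2,3-dibromofuran, so one equivalent of 2 should stop at the monoarylated bromide.

Step 2
Reactants: 3 3-bromo-2-(4-methoxyphenyl)furan; 4 3,5-dimethoxyphenylboronic acid
Product: 5 3-(3,5-dimethoxyphenyl)-2-(4-methoxyphenyl)furan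
Conditions: Pd(OAc)2 (3 mol %), SPhos, K3PO4, toluene/H2O, 100 °C
Reagents that add atoms: none
Why: Suzuki–Miyaura coupling of the remaining crowded β-bromide, for which the bulky electron-rich biarylphosphine SPhos is a standard answer, and no other halide is left to compete.

Step 3
Reactants: 5 3-(3,5-dimethoxyphenyl)-2-(4-methoxyphenyl)furan
Product: 7 5-bromo-3-(3,5-dimethoxyphenyl)-2-(4-methoxyphenyl)furan, via 5-lithiofuran 6 (not isolated)
Conditions: n-BuLi (1.05 equiv), THF, −78 → −20 °C; cannulated into BrCCl2CCl2Br, THF, −78 °C; product used promptly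
Reagents that add atoms: 1,2-dibromo-1,1,2,2-tetrachloroethane, BrC(Cl)(Cl)C(Cl)(Cl)Br
Why: Furan α-lithiation followed by bromine transfer to the carbanion: C5–H is the only furan α-hydrogen and the most acidic C–H of 5, it is metalated below the 0 °C to room temperature range that directed lithiation between two methoxy groups normally needs, and a carbanion quench avoids the electrophilic ring bromination of the dimethoxyphenyl group that NBS or Br2 would invite.

Step 4
Reactants: 7 5-bromo-3-(3,5-dimethoxyphenyl)-2-(4-methoxyphenyl)furan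
Product: 10 4-bromo-3-(3,5-dimethoxyphenyl)-2-(4-methoxyphenyl)furan, via 5-bromo-4-lithiofuran 8 (not isolated), via 4-bromo-5-lithiofuran 9 (not isolated)
Conditions: LiN(iPr)2 (1.1 equiv, added slowly to 7), THF, −78 °C; MeOH, −78 °C → rt
Reagents that add atoms: none
Why: Base-induced halogen dance as known for 2-bromofurans: LiN(iPr)2 removes the sole remaining furan hydrogen next to bromine to give 8, intermolecular bromine–lithium exchanges then drain the system into the more stable α-lithio-β-bromofuran 9, and methanol protonates it.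

Step 5
Reactants: 10 4-bromo-3-(3,5-dimethoxyphenyl)-2-(4-methoxyphenyl)furan
Product: 13 pentacarbonyl{[4-(3,5-dimethoxyphenyl)-5-(4-methoxyphenyl)furan-3-yl](methoxy)methylidene}chromium, via 4-lithiofuran 11 (not isolated), via lithium acylchromate 12 (not isolated)
Conditions: t-BuLi (2.0 equiv), THF, −78 °C; Cr(CO)6, −78 → 0 °C; solvent exchange; Me3OBF4, CH2Cl2, 0 °C → rt
Reagents that add atoms: hexacarbonylchromium Cr(CO)6, O=C=[Cr](=C=O)(=C=O)(=C=O)(=C=O)=C=O; trimethyloxonium tetrafluoroborate Me3OBF4, C[O+](C)C.F[B-](F)(F)F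
Why: Fischer carbene complex synthesis: fast bromine–lithium exchange at −78 °C gives β-furyllithium 11, which adds to a carbonyl ligand of Cr(CO)6, and hard O-methylation of acylchromate 12 with Me3OBF4 fixes the methoxycarbene, the same sequence that turns 3-bromofuran into the parent 3-furyl complex.

Step 6
Reactants: 13 pentacarbonyl{[4-(3,5-dimethoxyphenyl)-5-(4-methoxyphenyl)furan-3-yl](methoxy)methylidene}chromium; 14 3,3-diethoxyprop-1-yne
Product: 16 6-(diethoxymethyl)-3-(3,5-dimethoxyphenyl)-4-methoxy-2-(4-methoxyphenyl)benzofuran-7-ol, via tricarbonylchromium arene complex 15 (not isolated)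
Conditions: 14 (2 equiv), THF (0.05 M), 55 °C, Ar; then air, Et2O, rt; Et3N-washed SiO2
Reagents that add atoms: none
Why: Dötz benzannulation: at 55 °C complex 13 loses one carbonyl ligand, alkyne 14 binds and inserts into the Cr=C bond so that its CH carbon bonds to the methoxy-bearing carbene carbon (C4–C5), and a second carbonyl ligand migrates onto the new carbene carbon that carries the acetal (C6–C7), giving a chromium-bound dienylketene. The one new ring, the six-membered benzo ring, closes by 6π electrocyclisation of this ketene through the furan C2=C3 bond onto the unsubstituted α-carbon (C7–C7a), and enolisation of the resulting cyclohexadienone gives the 7-phenol as its Cr(CO)3 complex 15, which air strips to free 16. The closest known reaction type is the benzannulation of 2-furyl and 3-furyl(methoxy)carbene pentacarbonylchromium complexes with terminal alkynes to methoxybenzofuranols. No stereocentre is created. Two selectivities are required: the orientation of the alkyne, secured by the size difference between H and CH(OEt)2 because the bulkier alkyne end regularly finishes next to the phenol carbon that stems from the carbonyl ligand, and the site of closure on the furan, secured because the second carbon flanking the carbene already bears the dimethoxyphenyl ring and lies across the formal single bond of the furan. The donor solvent THF, the chromium centre and the methoxy heteroatom all favour carbonyl insertion over five-ring formation, and base-washed silica protects the acetal beside the free phenol.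

Step 7
Reactants: 16 6-(diethoxymethyl)-3-(3,5-dimethoxyphenyl)-4-methoxy-2-(4-methoxyphenyl)benzofuran-7-ol
Product: 17 6-(diethoxymethyl)-3-(3,5-dimethoxyphenyl)-4-methoxy-2-(4-methoxyphenyl)benzofuran-7-yl trifluoromethanesulfonate
Conditions: PhNTf2, Et3N, DMAP (cat.), CH2Cl2, 0 °C → rt
Reagents that add atoms: N-phenylbis(trifluoromethanesulfonimide) PhNTf2, O=S(=O)(N(c1ccccc1)S(=O)(=O)C(F)(F)F)C(F)(F)F
Why: Phenol triflation with the mild sulfonyl donor PhNTf2 under amine base, conditions that are never acidic and so spare the diethyl acetal and the electron-rich rings.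

Step 8
Reactants: 17 6-(diethoxymethyl)-3-(3,5-dimethoxyphenyl)-4-methoxy-2-(4-methoxyphenyl)benzofuran-7-yl trifluoromethanesulfonate
Product: 19 3-(3,5-dimethoxyphenyl)-4-methoxy-2-(4-methoxyphenyl)benzofuran-6-carbaldehyde, via deoxygenated acetal 18 (not isolated)
Conditions: Pd(OAc)2 (5 mol %), Fe(C5H4PPh2)2 (dppf), HCO2H, Et3N, DMF, 80 °C; then 1 M HCl, THF, rt
Reagents that add atoms: water, O
Why: Palladium-catalysed formate hydrogenolysis of an aryl triflate (oxidative addition, formate for triflate exchange, loss of CO2 to a palladium hydride, reductive elimination), a standard way to delete the phenol left by this kind of benzannulation, followed by routine acid hydrolysis of the diethyl acetal in the same flask.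

Step 9
Reactants: 19 3-(3,5-dimethoxyphenyl)-4-methoxy-2-(4-methoxyphenyl)benzofuran-6-carbaldehyde
Product: 21 3-(3,5-dihydroxyphenyl)-4-hydroxy-2-(4-hydroxyphenyl)benzofuran-6-carbaldehyde (CNP0078653.0), via tetrakis(dibromoboryl) ether 20 (not isolated)
Conditions: BBr3 (8 equiv), CH2Cl2, −78 °C → rt; ice/H2O
Reagents that add atoms: none
Why: Lewis-acid cleavage of aryl methyl ethers: BBr3 converts all four methoxy groups into aryloxyboron bromides with loss of MeBr, water hydrolyses them to the phenols, and aromatic aldehydes and 2,3-diarylbenzofurans are routinely carried through this treatment.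

Compound list
1 | 2,3-dibromofuran | Brc1ccoc1Br | starting material
2 | 4-methoxyphenylboronic acid | COc1ccc(cc1)B(O)O | starting material
3 | 3-bromo-2-(4-methoxyphenyl)furan | COc1ccc(cc1)-c1occc1Br | intermediate
4 | 3,5-dimethoxyphenylboronic acid | COc1cc(OC)cc(c1)B(O)O | starting material
5 | 3-(3,5-dimethoxyphenyl)-2-(4-methoxyphenyl)furan | COc1ccc(cc1)-c1occc1-c1cc(OC)cc(OC)c1 | intermediate
6 | [4-(3,5-dimethoxyphenyl)-5-(4-methoxyphenyl)furan-2-yl]lithium | [Li]c1cc(-c2cc(OC)cc(OC)c2)c(-c2ccc(OC)cc2)o1 | intermediate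
7 | 5-bromo-3-(3,5-dimethoxyphenyl)-2-(4-methoxyphenyl)furan | Brc1cc(-c2cc(OC)cc(OC)c2)c(-c2ccc(OC)cc2)o1 | intermediate
8 | [2-bromo-4-(3,5-dimethoxyphenyl)-5-(4-methoxyphenyl)furan-3-yl]lithium | [Li]c1c(Br)oc(-c2ccc(OC)cc2)c1-c1cc(OC)cc(OC)c1 | intermediate
9 | [3-bromo-4-(3,5-dimethoxyphenyl)-5-(4-methoxyphenyl)furan-2-yl]lithium | [Li]c1oc(-c2ccc(OC)cc2)c(-c2cc(OC)cc(OC)c2)c1Br | intermediate
10 | 4-bromo-3-(3,5-dimethoxyphenyl)-2-(4-methoxyphenyl)furan | Brc1coc(-c2ccc(OC)cc2)c1-c1cc(OC)cc(OC)c1 | intermediate
11 | [4-(3,5-dimethoxyphenyl)-5-(4-methoxyphenyl)furan-3-yl]lithium | [Li]c1coc(-c2ccc(OC)cc2)c1-c1cc(OC)cc(OC)c1 | intermediate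
12 | lithium pentacarbonyl{[4-(3,5-dimethoxyphenyl)-5-(4-methoxyphenyl)furan-3-yl]carbonyl}chromate | [Li+].[O-]C(=[Cr](=C=O)(=C=O)(=C=O)(=C=O)=C=O)c1coc(-c2ccc(OC)cc2)c1-c1cc(OC)cc(OC)c1 | intermediate
13 | pentacarbonyl{[4-(3,5-dimethoxyphenyl)-5-(4-methoxyphenyl)furan-3-yl](methoxy)methylidene}chromium | COC(=[Cr](=C=O)(=C=O)(=C=O)(=C=O)=C=O)c1coc(-c2ccc(OC)cc2)c1-c1cc(OC)cc(OC)c1 | intermediate
14 | 3,3-diethoxyprop-1-yne | CCOC(OCC)C#C | starting material
15 | tricarbonylchromium η6-complex of 16, metal on the new benzo ring (the η6 bond is written as a dot) | CCOC(OCC)c1cc(OC)c2c(-c3cc(OC)cc(OC)c3)c(-c3ccc(OC)cc3)oc2c1O.O=C=[Cr](=C=O)=C=O | intermediate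
16 | 6-(diethoxymethyl)-3-(3,5-dimethoxyphenyl)-4-methoxy-2-(4-methoxyphenyl)benzofuran-7-ol | CCOC(OCC)c1cc(OC)c2c(-c3cc(OC)cc(OC)c3)c(-c3ccc(OC)cc3)oc2c1O | intermediate
17 | 6-(diethoxymethyl)-3-(3,5-dimethoxyphenyl)-4-methoxy-2-(4-methoxyphenyl)benzofuran-7-yl trifluoromethanesulfonate | CCOC(OCC)c1cc(OC)c2c(-c3cc(OC)cc(OC)c3)c(-c3ccc(OC)cc3)oc2c1OS(=O)(=O)C(F)(F)F | intermediate
18 | 6-(diethoxymethyl)-3-(3,5-dimethoxyphenyl)-4-methoxy-2-(4-methoxyphenyl)benzofuran | CCOC(OCC)c1cc(OC)c2c(-c3cc(OC)cc(OC)c3)c(-c3ccc(OC)cc3)oc2c1 | intermediate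
19 | 3-(3,5-dimethoxyphenyl)-4-methoxy-2-(4-methoxyphenyl)benzofuran-6-carbaldehyde | O=Cc1cc(OC)c2c(-c3cc(OC)cc(OC)c3)c(-c3ccc(OC)cc3)oc2c1 | intermediate
20 | 3-[3,5-bis(dibromoboryloxy)phenyl]-4-(dibromoboryloxy)-2-[4-(dibromoboryloxy)phenyl]benzofuran-6-carbaldehyde | O=Cc1cc(OB(Br)Br)c2c(-c3cc(OB(Br)Br)cc(OB(Br)Br)c3)c(-c3ccc(OB(Br)Br)cc3)oc2c1 | intermediate
21 | 3-(3,5-dihydroxyphenyl)-4-hydroxy-2-(4-hydroxyphenyl)benzofuran-6-carbaldehyde | O=Cc1cc(O)c2c(-c3cc(O)cc(O)c3)c(-c3ccc(O)cc3)oc2c1 | target

Total step count: 9. Longest linear sequence: 9 steps (1 → 21).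

Steps most likely to fail

Step 6 (benzannulation).
- **Risk:** The inductively withdrawing acetal may slow alkyne uptake, so that thermal decay of the crowded carbene complex or annulation without carbonyl insertion competes. Ethanol may also be lost from the acetal beside the free phenol during demetallation and chromatography.
- **Fallback:** It keeps the same three bonds and the same ring closure but carries the C6 carbon at the alcohol oxidation level. It sets out from 13, which is heated in THF with commercial tert-butyldimethyl(prop-2-yn-1-yloxy)silane, a well-behaved partner in this annulation. This should give the tricarbonylchromium arene complex F1 and, after exposure to air, the silyloxymethyl benzofuran-7-ol F2. PhNTf2/Et3N should then give the aryl triflate F3, the catalyst system of step 8 (without the acid treatment) the deoxygenated silyl ether F4, and Bu4NF the benzylic alcohol F5. MnO2 in CH2Cl2 oxidises the alcohol to the aldehyde, and the route is rejoined at 19.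

Step 4 (halogen dance).
- **Risk:** Deprotonation at the crowded C4–H between the aryl ring and bromine may be incomplete. The chain of bromine transfers may stall and leave mixtures of non-, mono- and dibrominated furans, or the base may metalate the dimethoxyphenyl ring.
- **Fallback:** It replaces bromine migration by a removable directing group and sets out from 5. The lithiofuran 6 made as in step 3 is quenched with CO2 to give the 4,5-diarylfuran-2-carboxylic acid F6. Two equivalents of LiN(iPr)2 at −78 °C should metalate ortho to the carboxylate, the α-position being blocked, to give the dilithiated carboxylate F7. BrCCl2CCl2Br then gives the 3-bromofuran-2-carboxylic acid F8. Protodecarboxylation with catalytic Ag2CO3 and AcOH in DMSO at 120 °C, the classical type of exit from 3-bromofuroic acids, returns to the route at 10.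

Step 5 (carbene complex).
- **Risk:** While the sparingly soluble Cr(CO)6 is taken up, lithium may migrate from the β- to the α-carbon by proton transfer. The flanking aryl ring may also slow the addition to the carbonyl ligand.
- **Fallback:** It reverses the polarity of the Cr–C bond formation and sets out from 10. Bromine–lithium exchange as before, to 11, is followed at once by CO2 at −78 °C to give the 4,5-diarylfuran-3-carboxylic acid F9. (COCl)2 with catalytic DMF gives the acid chloride F10. Disodium pentacarbonylchromate F11, prepared from Cr(CO)6 and NaC10H8 (sodium naphthalenide) in THF at −78 °C, is acylated by this chloride to give the sodium acylchromate F12. Me3OBF4 methylates this salt on oxygen, and the route is rejoined at 13.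

Further compounds
F1 | step 6 | tricarbonylchromium η6-complex of F2, metal on the new benzo ring (the η6 bond is written as a dot) | CC(C)(C)[Si](C)(C)OCc1cc(OC)c2c(-c3cc(OC)cc(OC)c3)c(-c3ccc(OC)cc3)oc2c1O.O=C=[Cr](=C=O)=C=O
F2 | step 6 | 6-({[tert-butyl(dimethyl)silyl]oxy}methyl)-3-(3,5-dimethoxyphenyl)-4-methoxy-2-(4-methoxyphenyl)benzofuran-7-ol | CC(C)(C)[Si](C)(C)OCc1cc(OC)c2c(-c3cc(OC)cc(OC)c3)c(-c3ccc(OC)cc3)oc2c1O
F3 | step 6 | 6-({[tert-butyl(dimethyl)silyl]oxy}methyl)-3-(3,5-dimethoxyphenyl)-4-methoxy-2-(4-methoxyphenyl)benzofuran-7-yl trifluoromethanesulfonate | CC(C)(C)[Si](C)(C)OCc1cc(OC)c2c(-c3cc(OC)cc(OC)c3)c(-c3ccc(OC)cc3)oc2c1OS(=O)(=O)C(F)(F)F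
F4 | step 6 | tert-butyl{[3-(3,5-dimethoxyphenyl)-4-methoxy-2-(4-methoxyphenyl)benzofuran-6-yl]methoxy}dimethylsilane | CC(C)(C)[Si](C)(C)OCc1cc(OC)c2c(-c3cc(OC)cc(OC)c3)c(-c3ccc(OC)cc3)oc2c1
F5 | step 6 | [3-(3,5-dimethoxyphenyl)-4-methoxy-2-(4-methoxyphenyl)benzofuran-6-yl]methanol | OCc1cc(OC)c2c(-c3cc(OC)cc(OC)c3)c(-c3ccc(OC)cc3)oc2c1
F6 | step 4 | 4-(3,5-dimethoxyphenyl)-5-(4-methoxyphenyl)furan-2-carboxylic acid | OC(=O)c1cc(-c2cc(OC)cc(OC)c2)c(-c2ccc(OC)cc2)o1
F7 | step 4 | lithium 4-(3,5-dimethoxyphenyl)-3-lithio-5-(4-methoxyphenyl)furan-2-carboxylate | [Li+].[O-]C(=O)c1oc(-c2ccc(OC)cc2)c(-c2cc(OC)cc(OC)c2)c1[Li]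
F8 | step 4 | 3-bromo-4-(3,5-dimethoxyphenyl)-5-(4-methoxyphenyl)furan-2-carboxylic acid | OC(=O)c1oc(-c2ccc(OC)cc2)c(-c2cc(OC)cc(OC)c2)c1Br
F9 | step 5 | 4-(3,5-dimethoxyphenyl)-5-(4-methoxyphenyl)furan-3-carboxylic acid | OC(=O)c1coc(-c2ccc(OC)cc2)c1-c1cc(OC)cc(OC)c1
F10 | step 5 | 4-(3,5-dimethoxyphenyl)-5-(4-methoxyphenyl)furan-3-carbonyl chloride | ClC(=O)c1coc(-c2ccc(OC)cc2)c1-c1cc(OC)cc(OC)c1
F11 | step 5 | disodium pentacarbonylchromate Na2Cr(CO)5 | [Na+].[Na+].O=C=[Cr-2](=C=O)(=C=O)(=C=O)=C=O
F12 | step 5 | sodium pentacarbonyl{[4-(3,5-dimethoxyphenyl)-5-(4-methoxyphenyl)furan-3-yl]carbonyl}chromate | [Na+].[O-]C(=[Cr](=C=O)(=C=O)(=C=O)(=C=O)=C=O)c1coc(-c2ccc(OC)cc2)c1-c1cc(OC)cc(OC)c1
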